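A closed, stirred vessel at constant temperature holds L, X and a little initiator Z, which together make E. The flask ash has been followed for some hours, and maple is an earlier run with less X.

| flask | L | X | Z | remark | time |
|---|---|---|---|---|---|
| ash | 0.050 M | 0.035 M | 1.9 mM | the very flask that is asked about, followed so far |  |
| maple | 0.050 M | 0.023 M | 1.9 mM | run made earlier |  |
| flask | 0.050 M | 0.0350 M | 1.9 mM |  | 2.5 d |

- ash (time / h: E / %, L / %): 3.00: 69.6, 27.9; 6.00: 69.1, 27.8; 15.0: 70.3, 27.6; 40.0: 69.6, 27.3
- maple (time / h: E / %, L / %): 0.417: 45.4, 52.5; 1.00: 45.8, 49.7; 2.00: 45.7, 48.7; 3.00: 45.8, 49.1

(readings scatter by 0.3 percentage points)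

- dawn: change nothing and wait 20 h more
- summer: at 2.5 d add X, 100% of the amount charged, then wait 20 h
- winter: at 2.5 d take out 90% of the E then present, then wait 20 h
- noon: at 2.5 d add L, 50.0% of the amount charged, then wait 20 h

* E, in percent of the L first charged, at 2.5 d
* which option adds most E ("none" when 2 percentage points or less is all one gets) (dawn / summer / winter / noon / none)
* E present, with what was taken out counted in, in percent of the L first charged, after summer
* E present, with what was taken out counted in, in percent of the L first charged, after noon

- E that was removed still counts
- what was read earlier has a scatter of 0.3 percentage points, one standard deviation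
- additions bring no volume worth counting

Two of us agree on the plateau. E formed per X charged reads 0.994 in ash and 0.996 in maple, so X goes one to one and is the limiting reagent. We part over summer. One of us holds that ash stays alive: fresh X meets the 27.3% of L still there, and E climbs. The other holds that the activity born of Z dies on its own clock, and maple shows that clock, because L keeps falling there without E forming, then levels off.

At the board, suppose the activity falls as exp(−t/τ) and the loss of L follows it. Integrating, L − L∞ falls with the same exponential. Take L∞ as the mean of the last two maple readings, 48.9%. The first two readings then give the activity lifetime τ = 0.388 h. This is a rough reading, since its second gap, 0.8 percentage points, stands near the scatter. Still, 2.5 d is 155 lifetimes, and doubling τ leaves 77.3. This reckoning is mine and sides with the dying flask.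

The forecast sides with it too: “This suggests the active species from Z dies within hours, independently of X”. It gives 69.7% at 2.5 d, best none, 70% after summer with a range up to 96%, and 69.7% after noon.

The simulation gives 70.0%, best none, 70.0% after summer and 70.0% after noon, so the dying flask wins.

    X + Q → E + G (k = 28000 L mol⁻¹ s⁻¹)
    L + G → Q (k = 16000 L mol⁻¹ s⁻¹)
    Z → 2 G (k = 0.0350 min⁻¹)
    2 G → D (k = 5.00 × 10⁸ L mol⁻¹ s⁻¹)
    2 Q → J (k = 1.60 × 10⁷ L mol⁻¹ s⁻¹)

In this flask Z gave the initiating radical G with a half-life of 0.33 h, while G took up L to form the chain carrier Q, and Q turned X into E, half of that turnover being done by 0.177 h. By 60.0 h X stood at 0% and Z at 0%, with L at 27.5%. Summer came at 2.5 d, roughly 155 times the τ read off the maple readings, 0.388 h, and it gained 0 points. The living view holds where X is present from the start: a neighbour flask with 0.14 M of X and the same Z reached 92.4% of E, yet at 60.0 h it held Z at 0% and X at 67%, with L at 7.56%.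

(The earlier runs and the new flask were computed on assumed constants; scatter was added.)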